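**Retrosynthetic overview**

1. The ester C–O bond between the two halves is made last: acid fragment A opens the oxirane CH2 of spiro-epoxide fragment B, so no hydroxyl protection is needed.
2. Both 2-(hydroxymethyl)acrylate units come from an E-selective Horner–Wadsworth–Emmons olefination of a ring aldehyde; in fragment B the new CH2OH then closes the oxepinone onto the neighbouring acid.
3. Fragment B core: the cis acid/aldehyde pair comes from cutting a cyclobutane that an allene [2+2] photocycloaddition fuses onto (S)-cryptone; the oxirane comes from the ketone and a sulfur ylide.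
4. Fragment A core: (R)-cryptone, trans conjugate vinylation with enolate triflation, vinyl to CHO, triflate to CH2OH.
5. Key step: Birch reduction of 4-isopropylanisole gives one achiral enone, which amine-catalysed enantioselective isomerisation turns into either cryptone antipode. Ring order: the carbocycles (from the arene), a temporary cyclobutane, the oxirane, the oxepinone last.

Assumption: the configuration is taken exactly as in the SMILES (the two cyclohexane units are then antipodal at the isopropyl centre), and which cinchona pseudo-enantiomer gives which cryptone is fixed by the sign of rotation (natural (R)-cryptone is levorotatory).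

**Route**

Step 1
Reactants: 1 4-isopropylanisole
Product: 3 4-isopropylcyclohex-3-en-1-one, via dienol ether 2 (not isolated)
Conditions: Li, NH3(l), t-BuOH, THF, −33 °C; then (CO2H)2 (aq), MeOH, rt
Reagents that add atoms: water, O
Why: Birch reduction gives the 2,5-dihydroanisole, and mild acid hydrolysis of this enol ether gives the unconjugated, achiral β,γ-enone without moving the ring double bond.

Step 2
Reactants: 3 4-isopropylcyclohex-3-en-1-one
Product: 4 (4R)-4-isopropylcyclohex-2-en-1-one ((R)-cryptone)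
Conditions: quinine-derived 9-amino-9-deoxy-epi-cinchona primary amine (10 mol %), 2-nitrobenzoic acid (20 mol %), toluene, −20 °C
Reagents that add atoms: none
Why: Enantioselective olefin isomerisation by iminium/dienamine catalysis, in which the primary amine forms the dienamine and the protonated quinuclidine delivers the proton to one face of C-4 (γ-protonation), so the achiral enone becomes the (R)-enone.

Step 3
Reactants: 3 4-isopropylcyclohex-3-en-1-one
Product: 5 (4S)-4-isopropylcyclohex-2-en-1-one ((S)-cryptone)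
Conditions: quinidine-derived pseudo-enantiomeric primary amine (10 mol %), 2-nitrobenzoic acid (20 mol %), toluene, −20 °C
Reagents that add atoms: none
Why: The same enantioselective olefin isomerisation (dienamine γ-protonation) with the pseudo-enantiomeric catalyst protonates the opposite face of C-4 and gives the (S)-enone.

Step 4
Reactants: 6 tert-butyl (diethoxyphosphoryl)acetate
Product: 7 tert-butyl 2-(diethoxyphosphoryl)-3-hydroxypropanoate (racemic)
Conditions: (CH2O)n (1.0 equiv), K2CO3 (10 mol %), THF, 0 °C → rt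
Reagents that add atoms: paraformaldehyde (formaldehyde), C=O
Why: Aldol-type hydroxymethylation of the stabilised phosphonate carbanion stops at the mono-adduct with one equivalent of formaldehyde; the new centre is racemic and is destroyed in the later olefination.

Step 5
Reactants: 4 (R)-cryptone
Product: 9 (3R,4R)-4-isopropyl-3-vinylcyclohex-1-en-1-yl trifluoromethanesulfonate, via magnesium enolate 8 (not isolated)
Conditions: CH2=CHMgBr, CuI (15 mol %), LiCl, THF, −78 °C; then Comins' reagent, −78 → 0 °C
Reagents that add atoms: vinylmagnesium bromide, C=C[Mg]Br; Comins' reagent (N-(5-chloropyridin-2-yl)-N-(trifluoromethylsulfonyl)trifluoromethanesulfonamide), FC(F)(F)S(=O)(=O)N(c1ccc(Cl)cn1)S(=O)(=O)C(F)(F)F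
Why: Copper-catalysed conjugate addition of the vinyl Grignard reagent occurs anti to the adjacent isopropyl group (trans 3,4-product), and the regiodefined enolate is trapped on oxygen as the enol triflate.

Step 6
Reactants: 9 (3R,4R)-4-isopropyl-3-vinylcyclohex-1-en-1-yl trifluoromethanesulfonate
Product: 10 (3R,4R)-3-formyl-4-isopropylcyclohex-1-en-1-yl trifluoromethanesulfonate
Conditions: O3, pyridine, CH2Cl2, −78 °C
Reagents that add atoms: ozone, [O-][O+]=O
Why: Pyridine-mediated reductive ozonolysis cleaves only the electron-richer terminal vinyl group, because the triflate-bearing ring alkene is deactivated, and it leaves both stereocentres untouched.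

Step 7
Reactants: 10 (3R,4R)-3-formyl-4-isopropylcyclohex-1-en-1-yl trifluoromethanesulfonate; 7 tert-butyl 2-(diethoxyphosphoryl)-3-hydroxypropanoate
Product: 11 tert-butyl (2E)-2-(hydroxymethyl)-3-[(1S,6R)-6-isopropyl-3-(trifluoromethylsulfonyloxy)cyclohex-2-en-1-yl]prop-2-enoate
Conditions: LiCl, DBU, MeCN, 0 °C → rt
Reagents that add atoms: none
Why: Horner–Wadsworth–Emmons olefination under Masamune–Roush conditions, in which the α-substituted phosphonate carbanion adds to the aldehyde and loses phosphate to give the favoured (E)-alkene (ring trans to the ester) without enolising the aldehyde.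

Step 8
Reactants: 11 tert-butyl (2E)-2-(hydroxymethyl)-3-[(1S,6R)-6-isopropyl-3-(trifluoromethylsulfonyloxy)cyclohex-2-en-1-yl]prop-2-enoate
Product: 12 tert-butyl (2E)-2-(hydroxymethyl)-3-[(1R,6R)-3-(hydroxymethyl)-6-isopropylcyclohex-2-en-1-yl]prop-2-enoate
Conditions: Bu3SnCH2OH, Pd(PPh3)4 (5 mol %), LiCl, 1,4-dioxane, 100 °C
Reagents that add atoms: (tributylstannyl)methanol, CCCC[Sn](CCCC)(CCCC)CO
Why: Stille cross-coupling of the enol triflate with the hydroxymethylstannane installs the allylic CH2OH at the fixed double-bond position and touches no stereocentre.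

Step 9
Reactants: 12 tert-butyl (2E)-2-(hydroxymethyl)-3-[(1R,6R)-3-(hydroxymethyl)-6-isopropylcyclohex-2-en-1-yl]prop-2-enoate
Product: 13 (2E)-2-(hydroxymethyl)-3-[(1R,6R)-3-(hydroxymethyl)-6-isopropylcyclohex-2-en-1-yl]prop-2-enoic acid (fragment A)
Conditions: 85 % H3PO4 (aq), toluene, rt
Reagents that add atoms: none
Why: Acid-catalysed tert-butyl ester cleavage (loss of the tert-butyl cation as isobutene) frees the acid under conditions mild enough for the two allylic alcohols.

Step 10
Reactants: 5 (S)-cryptone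
Product: 14 (1R,5S,6S)-5-isopropyl-8-methylidenebicyclo[4.2.0]octan-2-one
Conditions: allene (10 equiv), hν (medium-pressure Hg lamp, Pyrex), THF, −78 °C
Reagents that add atoms: allene (propa-1,2-diene), C=C=C
Why: Enone–allene [2+2] photocycloaddition adds head-to-head (methylidene carbon next to the α-carbon) on the face anti to the isopropyl group and closes to the cis-fused cyclobutane, which sets both ring-fusion centres cis to each other and trans to isopropyl.

Step 11
Reactants: 14 (1R,5S,6S)-5-isopropyl-8-methylidenebicyclo[4.2.0]octan-2-one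
Product: 15 (1R,2R,5S,6S)-5-isopropyl-8-methylidenespiro[bicyclo[4.2.0]octane-2,2'-oxirane]
Conditions: [Me3S]I, KN(SiMe3)2, THF, −10 → 0 °C
Reagents that add atoms: trimethylsulfonium iodide, C[S+](C)C.[I-]
Why: Corey–Chaykovsky epoxidation, in which the unstabilised sulfonium ylide adds irreversibly to the ketone from the convex axial face anti to the cyclobutane, so the oxirane CH2 ends up on the isopropyl face and the oxygen on the cyclobutane face.

Step 12
Reactants: 15 (1R,2R,5S,6S)-5-isopropyl-8-methylidenespiro[bicyclo[4.2.0]octane-2,2'-oxirane]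
Product: 16 (1S,2R,5S,6S)-5-isopropylspiro[bicyclo[4.2.0]octane-2,2'-oxiran]-8-one
Conditions: O3, pyridine, CH2Cl2, −78 °C
Reagents that add atoms: ozone, [O-][O+]=O
Why: Reductive ozonolysis of the exocyclic methylidene gives the cyclobutanone, while the oxirane is inert to ozone and no stereocentre is touched.

Step 13
Reactants: 16 (1S,2R,5S,6S)-5-isopropylspiro[bicyclo[4.2.0]octane-2,2'-oxiran]-8-one
Product: 19 (3R,4S,5S,6S)-5-formyl-6-isopropyl-1-oxaspiro[2.5]octane-4-carboxylic acid, via silyl enol ether 17 (not isolated), via silyl ester 18 (not isolated)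
Conditions: LiN(SiMe3)2, Me3SiCl, THF, −78 °C; then O3, pyridine, CH2Cl2, −78 °C; then pH 5 buffer
Reagents that add atoms: ozone, [O-][O+]=O; chlorotrimethylsilane, C[Si](C)(C)Cl (its atoms stay only in 17 and 18)
Why: Kinetic deprotonation at the unhindered cyclobutanone CH2 with in situ silylation gives the cyclobutene silyl enol ether, and its ozonolysis cuts the four-membered ring into an acid and an aldehyde that stay cis because neither ring-fusion centre is touched.

Step 14
Reactants: 19 (3R,4S,5S,6S)-5-formyl-6-isopropyl-1-oxaspiro[2.5]octane-4-carboxylic acid; 7 tert-butyl 2-(diethoxyphosphoryl)-3-hydroxypropanoate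
Product: 20 (3R,4S,5R,6S)-5-[(1E)-3-tert-butoxy-2-(hydroxymethyl)-3-oxoprop-1-en-1-yl]-6-isopropyl-1-oxaspiro[2.5]octane-4-carboxylic acid
Conditions: LiCl, DBU, MeCN, 0 °C → rt; then citric acid (aq)
Reagents that add atoms: none
Why: Horner–Wadsworth–Emmons olefination (Masamune–Roush conditions) of the aldehyde, which is released from its lactol form, gives the (E)-acrylate as in step 7 and leaves the carboxylate α-centre untouched.

Step 15
Reactants: 20 (3R,4S,5R,6S)-5-[(1E)-3-tert-butoxy-2-(hydroxymethyl)-3-oxoprop-1-en-1-yl]-6-isopropyl-1-oxaspiro[2.5]octane-4-carboxylic acid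
Product: 22 tert-butyl (5aR,6S,9R,9aS)-6-isopropyl-1-oxo-1,3,5a,6,7,8-hexahydro-9aH-spiro[2-benzoxepine-9,2'-oxirane]-4-carboxylate (fragment B), via mixed anhydride 21 (not isolated)
Conditions: 2-methyl-6-nitrobenzoic anhydride, DMAP (10 mol %), Et3N, CH2Cl2 (2 mM), rt
Reagents that add atoms: 2-methyl-6-nitrobenzoic anhydride, Cc1cccc([N+](=O)[O-])c1C(=O)OC(=O)c1c(C)cccc1[N+](=O)[O-] (its atoms stay only in 21)
Why: Shiina lactonisation through the mixed anhydride closes the seven-membered lactone, which only the (E)-acrylate with its CH2OH cis to the ring can do, and no stereocentre changes.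

Step 16
Reactants: 22 tert-butyl (5aR,6S,9R,9aS)-6-isopropyl-1-oxo-1,3,5a,6,7,8-hexahydro-9aH-spiro[2-benzoxepine-9,2'-oxirane]-4-carboxylate; 13 fragment A acid (1.5 equiv)
Product: 23 tert-butyl (5aR,6S,9R,9aS)-9-hydroxy-9-[({(2E)-2-(hydroxymethyl)-3-[(1R,6R)-3-(hydroxymethyl)-6-isopropylcyclohex-2-en-1-yl]prop-2-enoyl}oxy)methyl]-6-isopropyl-1-oxo-1,3,5a,6,7,8,9,9a-octahydro-2-benzoxepine-4-carboxylate
Conditions: Cs2CO3 (0.3 equiv), DMF, 60 °C
Reagents that add atoms: none
Why: SN2 ring opening of the spiro-epoxide at its CH2 carbon by the caesium carboxylate, buffered by excess free acid, forms the ester and leaves the tertiary C–O bond, hence the (R)-carbinol centre, intact.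

Step 17
Reactants: 23 the coupled tert-butyl ester
Product: 24 (5aR,6S,9R,9aS)-9-hydroxy-9-[({(2E)-2-(hydroxymethyl)-3-[(1R,6R)-3-(hydroxymethyl)-6-isopropylcyclohex-2-en-1-yl]prop-2-enoyl}oxy)methyl]-6-isopropyl-1-oxo-1,3,5a,6,7,8,9,9a-octahydro-2-benzoxepine-4-carboxylic acid (target)
Conditions: 85 % H3PO4 (aq), CH2Cl2, rt
Reagents that add atoms: none
Why: Acid-catalysed tert-butyl ester cleavage (isobutene loss) frees the last carboxylic acid without touching the lactone, the inter-fragment ester, the allylic alcohols or the tertiary alcohol.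

**Compound list**

1 | 4-isopropylanisole | COc1ccc(cc1)C(C)C | starting material
2 | 1-methoxy-4-isopropylcyclohexa-1,4-diene | COC1=CCC(C(C)C)=CC1 | intermediate (not isolated)
3 | 4-isopropylcyclohex-3-en-1-one | CC(C)C1=CCC(=O)CC1 | intermediate
4 | (4R)-4-isopropylcyclohex-2-en-1-one, (R)-cryptone | CC(C)[C@H]1CCC(=O)C=C1 | intermediate
5 | (4S)-4-isopropylcyclohex-2-en-1-one, (S)-cryptone | CC(C)[C@@H]1CCC(=O)C=C1 | intermediate
6 | tert-butyl (diethoxyphosphoryl)acetate | CCOP(=O)(OCC)CC(=O)OC(C)(C)C | starting material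
7 | tert-butyl 2-(diethoxyphosphoryl)-3-hydroxypropanoate (racemic) | CCOP(=O)(OCC)C(CO)C(=O)OC(C)(C)C | intermediate
8 | bromomagnesium (3R,4R)-4-isopropyl-3-vinylcyclohex-1-en-1-olate | CC(C)[C@H]1CCC(O[Mg]Br)=C[C@@H]1C=C | intermediate (not isolated)
9 | (3R,4R)-4-isopropyl-3-vinylcyclohex-1-en-1-yl trifluoromethanesulfonate | CC(C)[C@H]1CCC(OS(=O)(=O)C(F)(F)F)=C[C@@H]1C=C | intermediate
10 | (3R,4R)-3-formyl-4-isopropylcyclohex-1-en-1-yl trifluoromethanesulfonate | CC(C)[C@H]1CCC(OS(=O)(=O)C(F)(F)F)=C[C@@H]1C=O | intermediate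
11 | tert-butyl (2E)-2-(hydroxymethyl)-3-[(1S,6R)-6-isopropyl-3-(trifluoromethylsulfonyloxy)cyclohex-2-en-1-yl]prop-2-enoate | CC(C)[C@H]1CCC(OS(=O)(=O)C(F)(F)F)=C[C@@H]1/C=C(\CO)C(=O)OC(C)(C)C | intermediate
12 | tert-butyl (2E)-2-(hydroxymethyl)-3-[(1R,6R)-3-(hydroxymethyl)-6-isopropylcyclohex-2-en-1-yl]prop-2-enoate | CC(C)[C@H]1CCC(CO)=C[C@@H]1/C=C(\CO)C(=O)OC(C)(C)C | intermediate
13 | (2E)-2-(hydroxymethyl)-3-[(1R,6R)-3-(hydroxymethyl)-6-isopropylcyclohex-2-en-1-yl]prop-2-enoic acid (fragment A) | CC(C)[C@H]1CCC(CO)=C[C@@H]1/C=C(\CO)C(=O)O | intermediate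
14 | (1R,5S,6S)-5-isopropyl-8-methylidenebicyclo[4.2.0]octan-2-one (cis-fused, cyclobutane trans to isopropyl) | CC(C)[C@@H]1CCC(=O)[C@H]2C(=C)C[C@@H]12 | intermediate
15 | (1R,2R,5S,6S)-5-isopropyl-8-methylidenespiro[bicyclo[4.2.0]octane-2,2'-oxirane] | CC(C)[C@@H]1CC[C@]2(CO2)[C@H]3C(=C)C[C@@H]13 | intermediate
16 | (1S,2R,5S,6S)-5-isopropylspiro[bicyclo[4.2.0]octane-2,2'-oxiran]-8-one | CC(C)[C@@H]1CC[C@]2(CO2)[C@H]3C(=O)C[C@@H]13 | intermediate
17 | trimethylsilyl enol ether of 16 (C7=C8 cyclobutene, other centres as in 16) | CC(C)[C@@H]1CC[C@]2(CO2)[C@H]3C(O[Si](C)(C)C)=C[C@@H]13 | intermediate (not isolated)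
18 | trimethylsilyl ester of 19 (centres as in 19) | CC(C)[C@@H]1CC[C@]2(CO2)[C@@H](C(=O)O[Si](C)(C)C)[C@H]1C=O | intermediate (not isolated)
19 | (3R,4S,5S,6S)-5-formyl-6-isopropyl-1-oxaspiro[2.5]octane-4-carboxylic acid (open form of the cis lactol) | CC(C)[C@@H]1CC[C@]2(CO2)[C@@H](C(=O)O)[C@H]1C=O | intermediate
20 | (3R,4S,5R,6S)-5-[(1E)-3-tert-butoxy-2-(hydroxymethyl)-3-oxoprop-1-en-1-yl]-6-isopropyl-1-oxaspiro[2.5]octane-4-carboxylic acid | CC(C)[C@@H]1CC[C@]2(CO2)[C@@H](C(=O)O)[C@H]1/C=C(\CO)C(=O)OC(C)(C)C | intermediate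
21 | mixed anhydride of 20 and 2-methyl-6-nitrobenzoic acid (centres as in 20) | CC(C)[C@@H]1CC[C@]2(CO2)[C@@H](C(=O)OC(=O)c3c(C)cccc3[N+](=O)[O-])[C@H]1/C=C(\CO)C(=O)OC(C)(C)C | intermediate (not isolated)
22 | tert-butyl (5aR,6S,9R,9aS)-6-isopropyl-1-oxo-1,3,5a,6,7,8-hexahydro-9aH-spiro[2-benzoxepine-9,2'-oxirane]-4-carboxylate (fragment B) | CC(C)[C@@H]1CC[C@]2(CO2)[C@H]3C(=O)OCC(C(=O)OC(C)(C)C)=C[C@@H]13 | intermediate
23 | tert-butyl ester of the target (name as in step 16) | CC(C)[C@H]1CCC(CO)=C[C@@H]1/C=C(\CO)C(=O)OC[C@@]1(O)CC[C@@H](C(C)C)[C@@H]2C=C(C(=O)OC(C)(C)C)COC(=O)[C@@H]21 | intermediate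
24 | CNP0361406.3 (name as in step 17) | CC(C)[C@H]1CCC(CO)=C[C@@H]1/C=C(\CO)C(=O)OC[C@@]1(O)CC[C@@H](C(C)C)[C@@H]2C=C(C(=O)O)COC(=O)[C@@H]21 | target

**Step count and weak points**

Total: 17 steps. Longest linear sequence: 10 steps (1, 3, 10, 11, 12, 13, 14, 15, 16, 17).

Step 3 (its twin, step 2, shares the risk). The isopropyl group may slow the γ-protonation and lower its selectivity, and the product can racemise through the same dienamine. The fallback sets out from 3: hydrogenation (H2, Pd/C, EtOAc) gives 4-isopropylcyclohexanone F1. Its enantiotopic α-CH2 groups are then told apart by deprotonation with lithium (S,S)-bis(1-phenylethyl)amide (LiCl, Me3SiCl in situ, THF, −100 °C), which gives the silyl enol ether F2. Saegusa oxidation with Pd(OAc)2 in MeCN comes back to the route at 5.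

Step 13. The base may instead remove the ring-fusion α-hydrogen, whose enolate would open the neighbouring oxirane, and the silyl enol ether may be α-hydroxylated rather than cleaved. The fallback sets out from 15 and needs no enolate: SeO2 (cat.)/t-BuOOH hydroxylates the cyclobutane CH2 next to the methylidene to give the allylic alcohol F3. O3/pyridine then gives the α-hydroxycyclobutanone F4, and NaIO4 (aq. THF) cleaves the ketol to acid plus aldehyde, which comes back at 19.

Step 16. The oxirane CH2 is neopentyl-like, fragment A is precious, and the lactone of 22 is an allylic ester that a carboxylate could attack. The fallback moves the fragment union to a C=C bond and sets out from 22 and 10. Epoxide 22 is opened with a large excess of cheap (diethoxyphosphoryl)acetic acid (Cs2CO3 cat., DMF, 60 °C) to give the phosphonoacetate F5. Hydroxymethylation with (CH2O)n/K2CO3 gives the hydroxymethyl phosphonoacetate F6. Separately, 10 is coupled with Bu3SnCH2OH (Pd(PPh3)4, LiCl) to give the hydroxymethyl aldehyde F7. Horner–Wadsworth–Emmons olefination of F6 with F7 (LiCl, DBU, MeCN) comes back at 23.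

**Further compounds**

F1 | step 3 | 4-isopropylcyclohexanone | CC(C)C1CCC(=O)CC1
F2 | step 3 | (4R)-[(4-isopropylcyclohex-1-en-1-yl)oxy]trimethylsilane | CC(C)[C@@H]1CCC(O[Si](C)(C)C)=CC1
F3 | step 13 | 7-hydroxy derivative of 15 (carbinol centre a mixture, other centres as in 15) | CC(C)[C@@H]1CC[C@]2(CO2)[C@H]3C(=C)C(O)[C@@H]13
F4 | step 13 | 7-hydroxy derivative of 16 (carbinol centre a mixture, other centres as in 16) | CC(C)[C@@H]1CC[C@]2(CO2)[C@H]3C(=O)C(O)[C@@H]13
F5 | step 16 | (diethoxyphosphoryl)acetate of the primary alcohol formed by opening 22 (centres as in 23) | CCOP(=O)(OCC)CC(=O)OC[C@@]1(O)CC[C@@H](C(C)C)[C@@H]2C=C(C(=O)OC(C)(C)C)COC(=O)[C@@H]21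
F6 | step 16 | 2-(diethoxyphosphoryl)-3-hydroxypropanoate analogue of F5 (new centre a mixture) | CCOP(=O)(OCC)C(CO)C(=O)OC[C@@]1(O)CC[C@@H](C(C)C)[C@@H]2C=C(C(=O)OC(C)(C)C)COC(=O)[C@@H]21
F7 | step 16 | (1R,6R)-3-(hydroxymethyl)-6-isopropylcyclohex-2-ene-1-carbaldehyde | CC(C)[C@H]1CCC(CO)=C[C@@H]1C=O
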